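**Retrosynthetic overview**
- The last step is only O-demethylation; before it, ring A (the 2-aryloxy-4-alkylphenol) and the 19-membered macrocycle are made together.
- Key disconnection: ring A is cut into a three-carbon acetonyl unit on the oxygen of ring B (O–CH2–CO–CH3, a 1,3-bis-nucleophile) and a three-carbon 2-alkyl-3-(dimethylamino)acrolein at the end of the side chain of ring D (a masked 2-alkylmalondialdehyde). One base-mediated [3+3] benzannulation closes the macrocycle and ring A.
- The open-chain precursor is cut at the ethylene bridge between rings B and C (Wittig, then hydrogenation) and at the diaryl ether between rings C and D (copper-catalysed coupling).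
- Order of ring formation: rings B, C and D are bought as benzene building blocks; the macrocycle and ring A form last, in the same operation.

Assumption: the target has no stereocentre and its 19-membered ring is taken as conformationally mobile, so there is no enantiomer to control and the SMILES is the full structural definition.

**Route**

Step 1
Reactants: 1 3-hydroxybenzyl alcohol; 2 triphenylphosphine hydrobromide
Product: 3 (3-hydroxybenzyl)triphenylphosphonium bromide
Conditions: MeCN, reflux, 4 h; salt filtered off
Reagents that add atoms: triphenylphosphine hydrobromide 2, [Br-].[PH+](c1ccccc1)(c1ccccc1)c1ccccc1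
Why: HBr turns the benzylic alcohol into the benzyl bromide in situ and triphenylphosphine quaternises it (SN2 phosphonium salt formation); the meta phenol is inert.

Step 2
Reactants: 4 methyl 4-(4-hydroxyphenyl)butanoate; 5 3-bromo-4,5-dimethoxybenzaldehyde
Product: 6 methyl 4-[4-(5-formyl-2,3-dimethoxyphenoxy)phenyl]butanoate
Conditions: CuI (10 mol %), picolinic acid (20 mol %), K3PO4 (2 equiv), DMSO, 90 °C
Reagents that add atoms: none
Why: Ullmann-type copper-catalysed C–O coupling of the phenoxide of 4 with the aldehyde-activated aryl bromide; the picolinic acid ligand copes with the ortho-methoxy group, and the anhydrous phosphate base spares aldehyde and methyl ester.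

Step 3
Reactants: 6 methyl 4-[4-(5-formyl-2,3-dimethoxyphenoxy)phenyl]butanoate; 3 (3-hydroxybenzyl)triphenylphosphonium bromide
Product: 7 methyl 4-[4-[5-[2-(3-hydroxyphenyl)ethenyl]-2,3-dimethoxyphenoxy]phenyl]butanoate (E/Z mixture)
Conditions: NaOMe (2.2 equiv), MeOH–THF, 0 °C to rt; aq NH4Cl
Reagents that add atoms: none
Why: Wittig olefination of the aryl aldehyde by the semi-stabilised benzylic ylide; one extra equivalent of base covers the phenol, methoxide leaves the methyl ester unchanged, and the E/Z ratio is irrelevant because the alkene is saturated next.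

Step 4
Reactants: 7 methyl 4-[4-[5-[2-(3-hydroxyphenyl)ethenyl]-2,3-dimethoxyphenoxy]phenyl]butanoate
Product: 8 methyl 4-[4-[5-[2-(3-hydroxyphenyl)ethyl]-2,3-dimethoxyphenoxy]phenyl]butanoate
Conditions: H2 (1 atm), Pd/C (10 wt %), EtOAc–MeOH, rt
Reagents that add atoms: none
Why: Heterogeneous catalytic hydrogenation saturates only the stilbene C=C (ester, aryl ethers and arenes are untouched); no stereocentre is created.

Step 5
Reactants: 8 methyl 4-[4-[5-[2-(3-hydroxyphenyl)ethyl]-2,3-dimethoxyphenoxy]phenyl]butanoate
Product: 9 4-[4-[5-[2-(3-hydroxyphenyl)ethyl]-2,3-dimethoxyphenoxy]phenyl]butanal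
Conditions: i-Bu2AlH (2.3 equiv), CH2Cl2, −78 °C; MeOH, then aq KNaC4H4O6
Reagents that add atoms: none
Why: DIBAL-H half-reduction of the methyl ester; the tetrahedral aluminium hemiacetal is stable at −78 °C and gives the aldehyde on work-up, the first equivalent of hydride being consumed by the phenol.

Step 6
Reactants: 9 4-[4-[5-[2-(3-hydroxyphenyl)ethyl]-2,3-dimethoxyphenoxy]phenyl]butanal; 10 tert-butoxybis(dimethylamino)methane (Bredereck's reagent)
Product: 11 (2E)-2-[(dimethylamino)methylidene]-4-[4-[5-[2-(3-hydroxyphenyl)ethyl]-2,3-dimethoxyphenoxy]phenyl]butanal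
Conditions: 10 (2.5 equiv), toluene, 60 °C; aq NH4Cl wash
Reagents that add atoms: tert-butoxybis(dimethylamino)methane 10, CN(C)C(OC(C)(C)C)N(C)C
Why: Bredereck aminomethylenation of the aldehyde α-CH2, driven by loss of tert-butanol and dimethylamine, gives the push–pull 2-alkyl-3-(dimethylamino)acrolein; the phenol only forms a salt with the reagent and is returned on work-up.

Step 7
Reactants: 11 (2E)-2-[(dimethylamino)methylidene]-4-[4-[5-[2-(3-hydroxyphenyl)ethyl]-2,3-dimethoxyphenoxy]phenyl]butanal; 12 chloroacetone
Product: 15 macrocyclic phenol (target skeleton; ring C as its dimethyl ether; ring A hydroxyl free), via aryloxyacetone 13 (not isolated), via macrocyclic dienaminone 14 (not isolated)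
Conditions: 12 (1.05 equiv), K2CO3 (1.5 equiv), NaI (cat.), DMF, 50 °C, 2 h; decanted solution added over 12 h to KOt-Bu (4 equiv), THF, 65 °C (2 mM final); AcOH
Reagents that add atoms: chloroacetone 12, CC(=O)CCl
Why: Proposed new method: Williamson O-alkylation of the phenoxide of 11 gives the 1,3-bis-nucleophilic aryloxyacetone 13; under KOt-Bu at high dilution its more acidic ArO–CH2 enolate condenses with the formyl carbon of the aminoacrolein (vinylogous aldol condensation, closing the 19-membered ring as dienaminone 14), and the methyl-ketone enolate then closes ring A by 6π-electrocyclisation onto the CH–NMe2 terminus with irreversible loss of Me2NH to the phenoxide; because the three-carbon electrophile is symmetric, either order of attack gives the same 2-aryloxy-4-alkylphenol and no stereocentre is formed; the closest known reaction type is the intermolecular Jutz-type [3+3] benzannulation of ketones with 3-aminoacroleins or vinamidinium salts to phenols, here run as a macrocyclisation.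

Step 8
Reactants: 15 macrocyclic phenol (ring C dimethyl ether)
Product: 16 CNP0495401.0 (target)
Conditions: BBr3 (6 equiv), CH2Cl2, −78 °C to rt; H2O
Reagents that add atoms: none
Why: BBr3 O-demethylation (Lewis-acid complexation, then SN2 attack of bromide on the methyl group) frees the catechol of ring C; the diaryl ether C–O bonds are not cleaved.

**Compound list**

1 | 3-hydroxybenzyl alcohol | OCc1cccc(O)c1 | starting material
2 | triphenylphosphine hydrobromide | [Br-].[PH+](c1ccccc1)(c1ccccc1)c1ccccc1 | starting material
3 | (3-hydroxybenzyl)triphenylphosphonium bromide | [Br-].Oc1cccc(C[P+](c2ccccc2)(c2ccccc2)c2ccccc2)c1 | intermediate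
4 | methyl 4-(4-hydroxyphenyl)butanoate | COC(=O)CCCc1ccc(O)cc1 | starting material
5 | 3-bromo-4,5-dimethoxybenzaldehyde | COc1cc(C=O)cc(Br)c1OC | starting material
6 | methyl 4-[4-(5-formyl-2,3-dimethoxyphenoxy)phenyl]butanoate | COC(=O)CCCc1ccc(Oc2cc(C=O)cc(OC)c2OC)cc1 | intermediate
7 | methyl 4-[4-[5-[2-(3-hydroxyphenyl)ethenyl]-2,3-dimethoxyphenoxy]phenyl]butanoate (E/Z mixture, geometry not defined) | COC(=O)CCCc1ccc(Oc2cc(C=Cc3cccc(O)c3)cc(OC)c2OC)cc1 | intermediate
8 | methyl 4-[4-[5-[2-(3-hydroxyphenyl)ethyl]-2,3-dimethoxyphenoxy]phenyl]butanoate | COC(=O)CCCc1ccc(Oc2cc(CCc3cccc(O)c3)cc(OC)c2OC)cc1 | intermediate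
9 | 4-[4-[5-[2-(3-hydroxyphenyl)ethyl]-2,3-dimethoxyphenoxy]phenyl]butanal | O=CCCCc1ccc(Oc2cc(CCc3cccc(O)c3)cc(OC)c2OC)cc1 | intermediate
10 | tert-butoxybis(dimethylamino)methane (Bredereck's reagent) | CN(C)C(OC(C)(C)C)N(C)C | starting material
11 | (2E)-2-[(dimethylamino)methylidene]-4-[4-[5-[2-(3-hydroxyphenyl)ethyl]-2,3-dimethoxyphenoxy]phenyl]butanal | CN(C)/C=C(/C=O)CCc1ccc(Oc2cc(CCc3cccc(O)c3)cc(OC)c2OC)cc1 | intermediate
12 | chloroacetone | CC(=O)CCl | starting material
13 | (2E)-2-[(dimethylamino)methylidene]-4-[4-[2,3-dimethoxy-5-[2-[3-(2-oxopropoxy)phenyl]ethyl]phenoxy]phenyl]butanal (aryloxyacetone) | CC(=O)COc1cccc(CCc2cc(OC)c(OC)c(Oc3ccc(CC/C(C=O)=C\N(C)C)cc3)c2)c1 | intermediate (not isolated)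
14 | macrocyclic dienaminone: 19-membered ring in which the former O–CH2 carbon (now sp2, still carrying the acetyl group and the oxygen of ring B) is joined through CH= to the carbon bearing the exocyclic =CH–NMe2 group (C=C geometries mobile, not defined) | CC(=O)C1=CC(=CN(C)C)CCc2ccc(cc2)Oc2cc(CCc3cccc(c3)O1)cc(OC)c2OC | intermediate (not isolated)
15 | macrocyclic phenol: the target with both hydroxyls of ring C as methyl ethers and the ring A hydroxyl free | Oc1ccc2cc1Oc1cccc(c1)CCc1cc(OC)c(OC)c(c1)Oc1ccc(cc1)CC2 | intermediate
16 | CNP0495401.0: 19-membered macrocyclic bis(bibenzyl) with one hydroxyl on ring A and a catechol on ring C (no stereocentre) | Oc1ccc2cc1Oc1cccc(c1)CCc1cc(O)c(O)c(c1)Oc1ccc(cc1)CC2 | target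

**Step count and risks**

Total step count: 8. Longest linear sequence: 7 (steps 2 to 8, from 4 and 5 to 16); step 1 is a one-step side branch that enters at step 3.

The three steps most likely to fail:

Step 7 (highest risk). The first C–C bond has to close a 19-membered ring in competition with oligomerisation and self-aldol of the aryloxyacetone, and the formyl group of a vinylogous formamide is a weak electrophile. The fallback sets out from aldehyde 9 and comes back at 15, keeping the two-ring closure but changing the electrophile and the oxidation level. Aldehyde 9 is O-alkylated with chloroacetone 12 (K2CO3, NaI, DMF, rt) to keto aldehyde F1. The aldehyde of F1 is α-methylenated (aqueous CH2O, catalytic pyrrolidine and propanoic acid, i-PrOH, 45 °C) to 2-methylidene aldehyde F2. Slow addition of F2 to DBU in MeCN at 60 °C (2 mM) closes the macrocycle and the six-membered ring by Michael addition and aldol condensation (Robinson annulation) to macrocyclic cyclohexenone F3. Aerobic dehydrogenation (Pd(O2CCF3)2, 2-(dimethylamino)pyridine, TsOH, O2, DMSO, 80 °C) then aromatises F3 to phenol 15.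

Step 6. The enolisable aliphatic aldehyde can self-condense under the basic aminal ester, and the free phenol consumes reagent. The fallback sets out from 9 and comes back at 11. Aldehyde 9 is converted with HC(OMe)3 and catalytic TsOH in MeOH into dimethyl acetal F4. Vilsmeier–Haack–Arnold formylation of the enol ether that F4 forms in situ (POCl3, DMF, 70 °C; then aqueous K2CO3, which also cleaves any aryl formate) gives 11.

Step 2. The bromide is flanked by a methoxy group, and aldehyde and ester must survive hot base. The fallback sets out from 5 and comes back at 6, replacing the copper-catalysed halide displacement by an oxidative coupling. Miyaura borylation of 5 (B2pin2, Pd(dppf)Cl2, KOAc, dioxane, 80 °C) gives pinacol boronate F5. Chan–Lam coupling of F5 with phenol 4 (Cu(OAc)2, pyridine, 4 Å molecular sieves, air, CH2Cl2, rt) gives 6.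

**Further compounds**

F1 | step 7 | 4-[4-[2,3-dimethoxy-5-[2-[3-(2-oxopropoxy)phenyl]ethyl]phenoxy]phenyl]butanal | CC(=O)COc1cccc(CCc2cc(OC)c(OC)c(Oc3ccc(CCCC=O)cc3)c2)c1
F2 | step 7 | 4-[4-[2,3-dimethoxy-5-[2-[3-(2-oxopropoxy)phenyl]ethyl]phenoxy]phenyl]-2-methylidenebutanal | CC(=O)COc1cccc(CCc2cc(OC)c(OC)c(Oc3ccc(CCC(=C)C=O)cc3)c2)c1
F3 | step 7 | macrocyclic 4-alkyl-6-aryloxycyclohex-2-en-1-one, the non-aromatic precursor of ring A inside the 19-membered ring (diastereomer mixture; both stereocentres are destroyed on aromatisation) | O=C1C=CC2CC1Oc1cccc(c1)CCc1cc(OC)c(OC)c(c1)Oc1ccc(cc1)CC2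
F4 | step 6 | 3-[2-[3-[4-(4,4-dimethoxybutyl)phenoxy]-4,5-dimethoxyphenyl]ethyl]phenol | COC(CCCc1ccc(Oc2cc(CCc3cccc(O)c3)cc(OC)c2OC)cc1)OC
F5 | step 2 | 3,4-dimethoxy-5-(4,4,5,5-tetramethyl-1,3,2-dioxaborolan-2-yl)benzaldehyde | COc1cc(C=O)cc(B2OC(C)(C)C(C)(C)O2)c1OC
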